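Amounts first: the two flasks hold the same charges and differ in run time.

| flask | substrate | coupling partner | time |
|---|---|---|---|
| grey | 24 mM | 36.0 mM | 25 min |
| amber | 24 mM | 36.0 mM | 40 min |

    substrate ⇌ reactive form (K1 = 1.6, k1 = 0.025 s⁻¹)
    coupling partner + reactive form → target (k2 = 0.020 L mol⁻¹ s⁻¹)
    substrate + reactive form → side product (k3 = 0.030 L mol⁻¹ s⁻¹)
    coupling partner + target ⇌ idle adduct, settled at all times (K4 = 41 L mol⁻¹)
    target → over-reaction product (k5 = 6.8 × 10⁻⁷ s⁻¹)

- a species is counted by the substrate in it: one side product counts as two
- amounts and yields of target count idle adduct too
- run time (grey): 25 min

1. which of the two there is more of at the end, counted by the substrate in each, grey (target / side product)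
2. which of the two there is more of at the end, counted by the substrate in each, amber (target / side product)
3. target at the end, in percent of the substrate charged, grey
4. target at the end, in percent of the substrate charged, amber

Substrate and reactive form relax in 0.284 min in grey, much faster than the run of 25 min, so I treat them as one pool split by the equilibrium constant. Free target has a half-life of 280 h against over-reaction, much longer than either run, so I drop that step.

Target gains with partner times reactive form. Side product, counted double, gains with substrate times reactive form. At the charged partner, a pool of 31.2 mM makes the two gains equal. I call this the crossover level, a selectivity factor written as a concentration. Below it, target gains faster. The charge of 24 mM stands below it, so I expect target ahead in grey and target ahead in amber.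

With the partner held, the pool feeds target by a pseudo-first-order loss at 0.0266 min⁻¹. The side loss is second order, and the pool equation solves. With C the crossover, S the charge and r the rate:

yield = (C/S) · ln[1 + (S/C) · (1 − exp(−r·t))]

Free partner falls, so holding it at its charge gives upper bounds:

grey 41.3%; amber 53.0%

Each target costs one partner, and the adduct ties up a further one for at most a share 0.596 of target. So partner stays above a floor, 20.2 mM in grey and 15.7 mM in amber. Scaling crossover and rate down to the floor gives lower bounds:

grey 25.9%; amber 28.5%

The midpoints of charge and floor, 28.1 mM and 25.8 mM, give my estimate, which is no bound:

grey 34.1%; amber 42.2%

The forecast says target in grey and target in amber, with 34% (31% to 37%) and 43% (39% to 46%), both central values inside my brackets, holding that “with the partner in excess, coupling stays ahead of the side product”.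

The flasks give 34.2% of target against 22.9% of side product in grey, and 43.0% against 26.9% in amber.

With its extra time taken away, amber gives 34.2% of target instead of 43.0%, so the difference in time is the main reason for the gap between the two flasks. The crossover falls as free partner falls, to 20.6 mM at 25.0 min in grey, still more than the 10.3 mM of substrate and reactive form then. A grey flask charged with 60 mM of substrate starts above the crossover, and it ends with 43.2% of side product against 23.9% of target.

Its constants were drawn at random within sensible limits, and the outcome is calculated.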